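**Strategy.** Everything rests on cutting ring A at C8–C8a and C4a–C5. The bond shared by rings A and C (C4a=C8a) is then the brominated C5=C6 double bond of a 2-aryl-3-methoxy-4-pyranone, and the meta-related O5 and O7 come from the two oxygen-bearing carbons of a bis(silyloxy)diene made from methyl acetoacetate. A single [4+2] benzannulation with in-flask loss of HBr, methanol and silicon should thus deliver ring A with free 5- and 7-hydroxyls and never touch the C3 methyl ether. The precursor is the 5-bromopyranone already carrying the diprenylated ring B, its 4'-oxygen masked as a TBS ether so that fluoride, not acid, finally frees the phenol flanked by two prenyl groups.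

Key step: step 10

Remark: the target is achiral (no stereocentre, no geometric isomerism in the prenyl groups), so no step has to set configuration; the racemic, non-isolated intermediates 10, 16 and 17 lose their stereocentres in the same flask.

**Route**

Step 1
Reactants: 1 4-bromophenol; 2 prenyl bromide (1-bromo-3-methylbut-2-ene)
Product: 3 4-bromo-2,6-bis(3-methylbut-2-en-1-yl)phenol
Conditions: NaH (2.2 equiv), PhMe, 0 °C; 2 (2.2 equiv), 0 → 20 °C
Reagents that add atoms: none
Why: Ortho C-alkylation of a sodium phenoxide in a non-polar solvent, where the tight ion aggregate shields oxygen, the para position is blocked by bromine, and both ortho carbons attack the primary terminus of the allylic bromide.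

Step 2
Reactants: 3 4-bromo-2,6-bis(3-methylbut-2-en-1-yl)phenol
Product: 4 (4-bromo-2,6-bis(3-methylbut-2-en-1-yl)phenoxy)(tert-butyl)dimethylsilane
Conditions: TBSCl, imidazole, DMAP (cat.), DMF, 40 °C
Reagents that add atoms: tert-butyl(chloro)dimethylsilane, CC(C)(C)[Si](C)(C)Cl
Why: Standard silylation of a phenol, warmed because of the two ortho substituents, giving an ether that tolerates organolithium, cross-coupling and Lewis-acid conditions and leaves with fluoride.

Step 3
Reactants: 4 (4-bromo-2,6-bis(3-methylbut-2-en-1-yl)phenoxy)(tert-butyl)dimethylsilane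
Product: 6 tert-butyldimethyl[2,6-bis(3-methylbut-2-en-1-yl)-4-(4,4,5,5-tetramethyl-1,3,2-dioxaborolan-2-yl)phenoxy]silane, via aryllithium 5 (not isolated)
Conditions: n-BuLi, THF, −78 °C; iPrOBpin, −78 → 20 °C; aq. NH4Cl
Reagents that add atoms: 2-isopropoxy-4,4,5,5-tetramethyl-1,3,2-dioxaborolane, CC(C)OB1OC(C)(C)C(C)(C)O1; n-butyllithium, [Li]CCCC (supplies the lithium of 5 only)
Why: Bromine–lithium exchange at −78 °C is faster than deprotonation of the benzylic-allylic CH2 groups, and the aryllithium is trapped by the borate ester to give the pinacol boronate.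

Step 4
Reactants: 7 pyromeconic acid (3-hydroxy-4H-pyran-4-one)
Product: 8 3-hydroxy-2-iodo-4H-pyran-4-one
Conditions: I2, Na2CO3, H2O, 20 °C; then HCl to pH 2
Reagents that add atoms: iodine, II
Why: Electrophilic iodination of the enolate of a 3-hydroxy-4-pyranone goes to C2, the only carbon ortho to the hydroxyl, as in the halogenation of kojic and pyromeconic acids.

Step 5
Reactants: 8 3-hydroxy-2-iodo-4H-pyran-4-one
Product: 9 2-iodo-3-methoxy-4H-pyran-4-one
Conditions: MeI, K2CO3, acetone, 40 °C
Reagents that add atoms: iodomethane, CI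
Why: Williamson O-methylation of the acidic enol, as for maltol and kojic acid ethers, under a carbonate base mild enough to spare the vinylogous acyl iodide.

Step 6
Reactants: 9 2-iodo-3-methoxy-4H-pyran-4-one
Product: 11 5-bromo-2-iodo-3-methoxy-4H-pyran-4-one, via trans-5,6-dibromide 10 (not isolated)
Conditions: Br2 (1.05 equiv), CH2Cl2, 0 °C; then Et3N, 0 → 20 °C
Reagents that add atoms: bromine, BrBr
Why: α-Bromination of an enone by addition–elimination (as in chromone to 3-bromochromone), in which bromine adds to the only CH=CH bond (C5=C6) and triethylamine removes the acidic H-5 with loss of the C6 bromide (E1cB), C2 being blocked by iodine.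

Step 7
Reactants: 11 5-bromo-2-iodo-3-methoxy-4H-pyran-4-one; 6 tert-butyldimethyl[2,6-bis(3-methylbut-2-en-1-yl)-4-(4,4,5,5-tetramethyl-1,3,2-dioxaborolan-2-yl)phenoxy]silane
Product: 12 5-bromo-2-[4-(tert-butyldimethylsilyloxy)-3,5-bis(3-methylbut-2-en-1-yl)phenyl]-3-methoxy-4H-pyran-4-one
Conditions: Pd(PPh3)4 (5 mol %), K3PO4, 1,4-dioxane/H2O (10:1), 60 °C
Reagents that add atoms: none
Why: Suzuki–Miyaura coupling that is site-selective for C2, because a C–I bond on the enone β-carbon (a vinylogous acyl iodide) undergoes oxidative addition far faster than the α C–Br bond, the moderate temperature protecting that bromide and the hindered aryl silyl ether.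

Step 8
Reactants: 13 methyl acetoacetate
Product: 14 methyl 3-(trimethylsilyloxy)but-2-enoate (E/Z mixture)
Conditions: TMSCl, Et3N, hexane, 20 °C
Reagents that add atoms: chlorotrimethylsilane, C[Si](C)(C)Cl
Why: O-Silylation of the enol of a β-keto ester with TMSCl and triethylamine, the standard first stage in the preparation of 1,3-bis(silyloxy)dienes.

Step 9
Reactants: 14 methyl 3-(trimethylsilyloxy)but-2-enoate
Product: 15 1-methoxy-1,3-bis(trimethylsilyloxy)buta-1,3-diene (isomer mixture at C1=C2, geometry irrelevant)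
Conditions: LDA, THF, −78 °C; TMSCl, −78 → 0 °C
Reagents that add atoms: chlorotrimethylsilane, C[Si](C)(C)Cl
Why: γ-Deprotonation of the β-silyloxy enoate with LDA and O-silylation of the resulting ester dienolate is the known preparation of this diene.

Step 10
Reactants: 12 5-bromo-2-[4-(tert-butyldimethylsilyloxy)-3,5-bis(3-methylbut-2-en-1-yl)phenyl]-3-methoxy-4H-pyran-4-one; 15 1-methoxy-1,3-bis(trimethylsilyloxy)buta-1,3-diene
Product: 18 2-[4-(tert-butyldimethylsilyloxy)-3,5-bis(3-methylbut-2-en-1-yl)phenyl]-5,7-dihydroxy-3-methoxy-4H-chromen-4-one, via cis-fused bromo cycloadduct 16 (not isolated), via 5,8-dihydrochromenone mixed ketal 17 (not isolated)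
Conditions: 15 (3 equiv), Yb(fod)3 (10 mol %), PhMe, 70 °C; then DBU, 0 → 20 °C; then 1 M HCl, THF, 20 °C
Reagents that add atoms: none
Why: Proposed new method: the electron-rich diene 15 should add in a normal-demand, strongly asynchronous Diels–Alder sense across the C5=C6 enone bond of 12, whose LUMO is lowered by the α-bromine and by Yb(III) chelation of the C4 carbonyl/3-OMe pair, the CH2 terminus of the diene (largest HOMO coefficient) bonding to the β-carbon C6 (future C8a) and the ketene-acetal carbon to C5 (future C4a). The closest known reaction types are the Diels–Alder/aromatisation of 1,3-bis(silyloxy)dienes and 1,1-dialkoxy-3-silyloxydienes with 2-haloquinones, the cycloaddition of 3-acyl- and 3-cyanochromones with silyloxydienes, and the amine-induced dehydrobromination of 3-bromochroman-4-ones to chromones. Ring A is closed in a suprafacial [4+2] mode to the cis-fused adduct 16 (if the addition were stepwise, conjugate addition at C6 would be followed by a 6-(enolexo)-exo-trig closure of the C5 enolate on the ester-level carbon). DBU then takes HBr out across C4a–C8a while C5 is still a mixed methyl silyl ketal, that is, before the bromine sits between two carbonyl groups where it could be lost reductively or trigger retro-Claisen opening, and dilute acid finally hydrolyses the ketal and the silyl enol ether of 17 so that the 5,7-dione tautomerises to the resorcinol ring. No stereocentre survives, so the configuration of 16 is immaterial. The step needs the diene to choose C5=C6 over the tetrasubstituted, donor-substituted C2=C3 bond and the electron-rich prenyl alkenes and to adopt the orientation that puts oxygen on C5 and C7; both follow from the polarisation of the bromo-enone, a mild lanthanide catalyst rather than a silyl triflate or TiCl4 is used so that the addition does not stall at an open-chain conjugate adduct, and the aryl TBS ether is inert to all three stages.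

Step 11
Reactants: 18 2-[4-(tert-butyldimethylsilyloxy)-3,5-bis(3-methylbut-2-en-1-yl)phenyl]-5,7-dihydroxy-3-methoxy-4H-chromen-4-one
Product: 19 5,7-dihydroxy-2-[4-hydroxy-3,5-bis(3-methylbut-2-en-1-yl)phenyl]-3-methoxy-4H-chromen-4-one (target)
Conditions: TBAF, AcOH, THF, 0 → 20 °C
Reagents that add atoms: none
Why: Fluoride cleavage of an aryl silyl ether, buffered with acetic acid, is fast, avoids any acid strong enough to cyclise an ortho-prenyl phenol to a chroman, and leaves the 5,7-dihydroxy-3-methoxychromone untouched.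

**Compound list**

1 | 4-bromophenol | Oc1ccc(Br)cc1 | starting material
2 | prenyl bromide (1-bromo-3-methylbut-2-ene) | CC(C)=CCBr | starting material
3 | 4-bromo-2,6-bis(3-methylbut-2-en-1-yl)phenol | CC(C)=CCc1cc(Br)cc(CC=C(C)C)c1O | intermediate
4 | (4-bromo-2,6-bis(3-methylbut-2-en-1-yl)phenoxy)(tert-butyl)dimethylsilane | CC(C)=CCc1cc(Br)cc(CC=C(C)C)c1O[Si](C)(C)C(C)(C)C | intermediate
5 | [4-(tert-butyldimethylsilyloxy)-3,5-bis(3-methylbut-2-en-1-yl)phenyl]lithium | [Li]c1cc(CC=C(C)C)c(O[Si](C)(C)C(C)(C)C)c(CC=C(C)C)c1 | intermediate (not isolated)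
6 | tert-butyldimethyl[2,6-bis(3-methylbut-2-en-1-yl)-4-(4,4,5,5-tetramethyl-1,3,2-dioxaborolan-2-yl)phenoxy]silane | CC(C)=CCc1cc(B2OC(C)(C)C(C)(C)O2)cc(CC=C(C)C)c1O[Si](C)(C)C(C)(C)C | intermediate
7 | pyromeconic acid (3-hydroxy-4H-pyran-4-one) | Oc1coccc1=O | starting material
8 | 3-hydroxy-2-iodo-4H-pyran-4-one | Oc1c(I)occc1=O | intermediate
9 | 2-iodo-3-methoxy-4H-pyran-4-one | COc1c(I)occc1=O | intermediate
10 | trans-5,6-dibromo-2-iodo-3-methoxy-5,6-dihydro-4H-pyran-4-one (racemic; one enantiomer drawn) | COC1=C(I)O[C@@H](Br)[C@H](Br)C1=O | intermediate (not isolated)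
11 | 5-bromo-2-iodo-3-methoxy-4H-pyran-4-one | COc1c(I)occ(Br)c1=O | intermediate
12 | 5-bromo-2-[4-(tert-butyldimethylsilyloxy)-3,5-bis(3-methylbut-2-en-1-yl)phenyl]-3-methoxy-4H-pyran-4-one | COc1c(-c2cc(CC=C(C)C)c(O[Si](C)(C)C(C)(C)C)c(CC=C(C)C)c2)occ(Br)c1=O | intermediate
13 | methyl acetoacetate | COC(=O)CC(C)=O | starting material
14 | methyl 3-(trimethylsilyloxy)but-2-enoate (E/Z mixture) | COC(=O)C=C(C)O[Si](C)(C)C | intermediate
15 | 1-methoxy-1,3-bis(trimethylsilyloxy)buta-1,3-diene (isomer mixture) | COC(O[Si](C)(C)C)=CC(=C)O[Si](C)(C)C | intermediate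
16 | 4a-bromo-2-[4-(tert-butyldimethylsilyloxy)-3,5-bis(3-methylbut-2-en-1-yl)phenyl]-3,5-dimethoxy-5,7-bis(trimethylsilyloxy)-4a,5,8,8a-tetrahydro-4H-chromen-4-one (racemic, cis ring fusion drawn as one enantiomer, C5 epimers) | COC1=C(c3cc(CC=C(C)C)c(O[Si](C)(C)C(C)(C)C)c(CC=C(C)C)c3)O[C@H]2CC(O[Si](C)(C)C)=CC(OC)(O[Si](C)(C)C)[C@@]2(Br)C1=O | intermediate (not isolated)
17 | 2-[4-(tert-butyldimethylsilyloxy)-3,5-bis(3-methylbut-2-en-1-yl)phenyl]-3,5-dimethoxy-5,7-bis(trimethylsilyloxy)-5,8-dihydro-4H-chromen-4-one (racemic at C5) | COc1c(-c2cc(CC=C(C)C)c(O[Si](C)(C)C(C)(C)C)c(CC=C(C)C)c2)oc2c(c1=O)C(OC)(O[Si](C)(C)C)C=C(O[Si](C)(C)C)C2 | intermediate (not isolated)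
18 | 2-[4-(tert-butyldimethylsilyloxy)-3,5-bis(3-methylbut-2-en-1-yl)phenyl]-5,7-dihydroxy-3-methoxy-4H-chromen-4-one | COc1c(-c2cc(CC=C(C)C)c(O[Si](C)(C)C(C)(C)C)c(CC=C(C)C)c2)oc2cc(O)cc(O)c2c1=O | intermediate
19 | 5,7-dihydroxy-2-[4-hydroxy-3,5-bis(3-methylbut-2-en-1-yl)phenyl]-3-methoxy-4H-chromen-4-one | COc1c(-c2cc(CC=C(C)C)c(O)c(CC=C(C)C)c2)oc2cc(O)cc(O)c2c1=O | target

**Step count and risk**

Total steps: 11. Longest linear sequence: 6 steps (steps 4, 5, 6, 7, 10, 11 from pyromeconic acid; equally steps 1, 2, 3, 7, 10, 11 from 4-bromophenol).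

Steps most likely to fail:

1. Step 10 (proposed new method). The bromo-enone may be too weak a dienophile, so the diene decomposes before it adds. The addition may also turn stepwise and stop after the first C–C bond; the open-chain adduct can then open at O1 and cyclise through its central carbon instead of the ester carbon. In the cis-fused adduct H-8a and bromine are not antiperiplanar, so dehydrobromination may be slow, and reductive loss of bromine or cleavage of the O1–C8a bond would strip ring A of its C8a oxygen. Fallback by known chemistry (ester formation, Baker–Venkataraman acyl shift, cyclodehydration), setting out from 4 and coming back at 18: bromine–lithium exchange on 4 (n-BuLi, THF, −78 °C) and a CO2 quench should give 4-(tert-butyldimethylsilyloxy)-3,5-bis(3-methylbut-2-en-1-yl)benzoic acid F1. Commercial 2-methoxy-1-(2,4,6-trihydroxyphenyl)ethanone (COCC(=O)c1c(O)cc(O)cc1O) is protected with MOMCl/iPr2NEt, the chelated ortho hydroxyl staying free, to 1-[2-hydroxy-4,6-bis(methoxymethoxy)phenyl]-2-methoxyethanone F2. Esterification of F2 with F1 (EDC·HCl, DMAP, CH2Cl2) gives 2-(2-methoxyacetyl)-3,5-bis(methoxymethoxy)phenyl 4-(tert-butyldimethylsilyloxy)-3,5-bis(3-methylbut-2-en-1-yl)benzoate F3. LiHMDS (THF, −78 → 0 °C) shifts the aroyl group from oxygen to carbon to give 1-[4-(tert-butyldimethylsilyloxy)-3,5-bis(3-methylbut-2-en-1-yl)phenyl]-3-[2-hydroxy-4,6-bis(methoxymethoxy)phenyl]-2-methoxypropane-1,3-dione F4. Methanolic HCl at 40 °C closes the pyranone by cyclodehydration and removes both acetals; the 4'-oxygen is still silylated, so no prenyl group has a free ortho phenol while acid is present. The product is 18, which continues with step 11.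

2. Step 6. Electrophilic bromine may attack the iodinated C2 instead of C5 (ipso exchange and halogen scrambling), or bromide may displace the activated C2 iodide during the elimination, giving a mixture of halides. Fallback in an all-bromine series, where such exchange is degenerate and selectivity in the coupling comes from position and not from halogen identity, setting out from 7 and coming back at 12: NBS (DMF, 0 °C) brominates 7 at C2 to 2-bromo-3-hydroxy-4H-pyran-4-one F5; MeI/K2CO3 gives 2-bromo-3-methoxy-4H-pyran-4-one F6; Br2 then Et3N gives 2,5-dibromo-3-methoxy-4H-pyran-4-one F7; Suzuki–Miyaura coupling of F7 with 6 under the conditions of step 7, site-selective for the bromide on the enone β-carbon C2, gives 12.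

3. Step 1. O-Alkylation, incomplete second C-alkylation and acid-induced ring closure of the ortho-prenyl phenol to a chroman during work-up may erode the dialkylated phenol. Fallback by iterative Claisen rearrangement and cross-metathesis, setting out from 1 and coming back at 4: O-allylation (allyl bromide, K2CO3, acetone) gives 1-(allyloxy)-4-bromobenzene F8; aromatic Claisen rearrangement (N,N-diethylaniline, 190 °C) gives 2-allyl-4-bromophenol F9; a second O-allylation gives 2-allyl-1-(allyloxy)-4-bromobenzene F10; a second Claisen rearrangement gives 2,6-diallyl-4-bromophenol F11; silylation (TBSCl, imidazole, DMF) gives (2,6-diallyl-4-bromophenoxy)(tert-butyl)dimethylsilane F12; cross-metathesis with 2-methylbut-2-ene (second-generation Ru–NHC benzylidene catalyst, CH2Cl2, 40 °C) turns both allyl groups into prenyl groups and gives 4.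

**Further compounds**

F1 | step 10 | 4-(tert-butyldimethylsilyloxy)-3,5-bis(3-methylbut-2-en-1-yl)benzoic acid | CC(C)=CCc1cc(C(=O)O)cc(CC=C(C)C)c1O[Si](C)(C)C(C)(C)C
F2 | step 10 | 1-[2-hydroxy-4,6-bis(methoxymethoxy)phenyl]-2-methoxyethanone | COCC(=O)c1c(O)cc(OCOC)cc1OCOC
F3 | step 10 | 2-(2-methoxyacetyl)-3,5-bis(methoxymethoxy)phenyl 4-(tert-butyldimethylsilyloxy)-3,5-bis(3-methylbut-2-en-1-yl)benzoate | COCC(=O)c1c(OC(=O)c2cc(CC=C(C)C)c(O[Si](C)(C)C(C)(C)C)c(CC=C(C)C)c2)cc(OCOC)cc1OCOC
F4 | step 10 | 1-[4-(tert-butyldimethylsilyloxy)-3,5-bis(3-methylbut-2-en-1-yl)phenyl]-3-[2-hydroxy-4,6-bis(methoxymethoxy)phenyl]-2-methoxypropane-1,3-dione (racemic, enolisable) | COC(C(=O)c1cc(CC=C(C)C)c(O[Si](C)(C)C(C)(C)C)c(CC=C(C)C)c1)C(=O)c1c(O)cc(OCOC)cc1OCOC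
F5 | step 6 | 2-bromo-3-hydroxy-4H-pyran-4-one | Oc1c(Br)occc1=O
F6 | step 6 | 2-bromo-3-methoxy-4H-pyran-4-one | COc1c(Br)occc1=O
F7 | step 6 | 2,5-dibromo-3-methoxy-4H-pyran-4-one | COc1c(Br)occ(Br)c1=O
F8 | step 1 | 1-(allyloxy)-4-bromobenzene | C=CCOc1ccc(Br)cc1
F9 | step 1 | 2-allyl-4-bromophenol | C=CCc1cc(Br)ccc1O
F10 | step 1 | 2-allyl-1-(allyloxy)-4-bromobenzene | C=CCOc1ccc(Br)cc1CC=C
F11 | step 1 | 2,6-diallyl-4-bromophenol | C=CCc1cc(Br)cc(CC=C)c1O
F12 | step 1 | (2,6-diallyl-4-bromophenoxy)(tert-butyl)dimethylsilane | C=CCc1cc(Br)cc(CC=C)c1O[Si](C)(C)C(C)(C)C
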